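## Retrosynthetic overview

- No ring is built: the chromanone core and its only stereocentre (C2, S) are bought intact as (2S)-naringenin, and every step is kept non-basic so C2 is never opened or epimerised.
- C8–prenyl bond: from a 5-O-prenyl ether by a Eu(III)-catalysed aromatic Claisen ([3,3] to C6) then Cope ([3,3] to C8) cascade.
- C3'–prenyl bond: from a 4'-O-(1,1-dimethylallyl) ether by a thermal ortho-Claisen ([3,3] with allylic inversion, giving the normal prenyl).
- The three phenols are told apart by acidity: 7-OH (most acidic) is silylated first, 4'-OH is then tert-prenylated, and the chelated 5-OH is prenylated last.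
- Both rearrangements run in one pot, then the silyl group is removed.

Assumption: (2S)-naringenin (CAS 480-41-1) is bought as the single enantiomer and its ee confirmed by chiral HPLC (much commercial "naringenin" is racemic). tert-Butyl 2-methylbut-3-en-2-yl carbonate is a catalogue reagent.

## Route

**Step 1**
Reactants: 1, (2S)-naringenin; 2, chlorotriisopropylsilane (TIPSCl)
Product: 3, (2S)-5-hydroxy-2-(4-hydroxyphenyl)-7-(triisopropylsilyloxy)chroman-4-one
Conditions: TIPSCl (1.05 equiv), imidazole, DMF, 0 °C
Reagents that add atoms: TIPSCl, CC(C)[Si](Cl)(C(C)C)C(C)C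
Why: Regioselective silyl ether formation: the 7-OH (para to C4=O, pKa about 8) is much more acidic than the 4'-OH (about 10) and the 5-OH is locked in a hydrogen bond to C4=O, so one equivalent of silyl chloride goes to O7; nothing basic enough to open the pyranone is present, so C2 stays S.

**Step 2**
Reactants: 3; 4, tert-butyl 2-methylbut-3-en-2-yl carbonate
Product: 5, (2S)-5-hydroxy-2-[4-(2-methylbut-3-en-2-yloxy)phenyl]-7-(triisopropylsilyloxy)chroman-4-one
Conditions: 4 (1.3 equiv), Pd(PPh3)4 (3 mol %), THF, 0 °C, stop at full conversion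
Reagents that add atoms: tert-butyl 2-methylbut-3-en-2-yl carbonate, C=CC(C)(C)OC(=O)OC(C)(C)C
Why: Tsuji–Trost O-allylation: decarboxylative ionisation gives a 1,1-dimethyl-π-allyl-Pd cation that the 4'-phenoxide (the only non-chelated OH) attacks at the more substituted terminus under kinetic control, giving the tertiary ether under near-neutral conditions that leave C2 and the TIPS ether alone.

**Step 3**
Reactants: 5; 6, 3-methylbut-2-en-1-ol (prenol)
Product: 7, (2S)-5-(3-methylbut-2-enyloxy)-2-[4-(2-methylbut-3-en-2-yloxy)phenyl]-7-(triisopropylsilyloxy)chroman-4-one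
Conditions: prenol, PPh3, DIAD, THF, 0 °C → rt
Reagents that add atoms: prenol, CC(C)=CCO
Why: Mitsunobu etherification alkylates the poorly nucleophilic, chelated 5-OH (the only OH left) by SN2 at the primary prenyl carbon under neutral conditions, so C2 is untouched.

**Step 4**
Reactants: 7
Product: 8, (2S)-5-hydroxy-2-[4-hydroxy-3-(3-methylbut-2-enyl)phenyl]-8-(3-methylbut-2-enyl)-7-(triisopropylsilyloxy)chroman-4-one
Conditions: Eu(fod)3 (10 mol %), PhCl, 60 °C; then 125 °C, Ar, one pot
Reagents that add atoms: none
Why: Eu(III) bound at C4=O/O5 triggers an aromatic Claisen [3,3] shift to C6 and then a Cope [3,3] shift to C8, placing the unrearranged prenyl at C8 (the 6-(1,1-dimethylallyl) isomer is the expected, separable by-product); on warming, the tertiary allyl aryl ether undergoes a thermal ortho-Claisen [3,3] shift that puts the normal prenyl at C3' (both ortho positions are equivalent), and neither event involves C2.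

**Step 5**
Reactants: 8
Product: 9, euchrestaflavanone A, (2S)-5,7-dihydroxy-2-[4-hydroxy-3-(3-methylbut-2-enyl)phenyl]-8-(3-methylbut-2-enyl)chroman-4-one
Conditions: TBAF, AcOH (1:1), THF, 0 °C
Reagents that add atoms: none
Why: Fluoride-mediated desilylation of the aryl silyl ether; the acetic acid buffer prevents the phenoxide-driven retro-oxa-Michael/quinone-methide opening that would racemise C2, and the non-acidic medium avoids chroman formation from the ortho-prenylphenols.

## Compound list

1 | (2S)-naringenin | Oc1ccc([C@@H]2CC(=O)c3c(O)cc(O)cc3O2)cc1 | starting material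
2 | chlorotriisopropylsilane | CC(C)[Si](Cl)(C(C)C)C(C)C | starting material
3 | (2S)-7-O-TIPS-naringenin | Oc1ccc([C@@H]2CC(=O)c3c(O)cc(O[Si](C(C)C)(C(C)C)C(C)C)cc3O2)cc1 | intermediate
4 | tert-butyl 2-methylbut-3-en-2-yl carbonate | C=CC(C)(C)OC(=O)OC(C)(C)C | starting material
5 | (2S)-4'-O-(1,1-dimethylallyl)-7-O-TIPS-naringenin | C=CC(C)(C)Oc1ccc([C@@H]2CC(=O)c3c(O)cc(O[Si](C(C)C)(C(C)C)C(C)C)cc3O2)cc1 | intermediate
6 | 3-methylbut-2-en-1-ol | CC(C)=CCO | starting material
7 | (2S)-5-O-prenyl-4'-O-(1,1-dimethylallyl)-7-O-TIPS-naringenin | C=CC(C)(C)Oc1ccc([C@@H]2CC(=O)c3c(OCC=C(C)C)cc(O[Si](C(C)C)(C(C)C)C(C)C)cc3O2)cc1 | intermediate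
8 | (2S)-7-O-TIPS-euchrestaflavanone A | CC(C)=CCc1cc([C@@H]2CC(=O)c3c(O)cc(O[Si](C(C)C)(C(C)C)C(C)C)c(CC=C(C)C)c3O2)ccc1O | intermediate
9 | euchrestaflavanone A | CC(C)=CCc1cc([C@@H]2CC(=O)c3c(O)cc(O)c(CC=C(C)C)c3O2)ccc1O | target

## Summary

Total steps: 5. Longest linear sequence: 5 (fully linear from 1).

Steps most likely to fail:

1. **Step 4 (one-pot Claisen–Cope plus ortho-Claisen).** Risks are Eu-induced loss of the tertiary ether, too much 6-(1,1-dimethylallyl) isomer, and chroman formation at 125 °C. Fallback: separate the two events. Heat 5 alone (PhMe, 120 °C) to form the 3'-prenylphenol, cap the new 4'-OH as a TBS ether, then run the Mitsunobu and Eu(fod)3 Claisen–Cope on a substrate with no tertiary ether, and remove both silyl groups together (one extra step).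

2. **Step 1 (7-OH versus 4'-OH selectivity).** Fallback: differentiate through the diacetate instead. Make the 7,4'-diacetate (Ac2O, pyridine), selectively cleave the more labile 7-acetate (imidazole/PhSH), silylate O7, then remove the 4'-acetate under neutral conditions (NH4OAc, aq. MeOH) to reach 3.

3. **Step 2 (branched versus linear O-allylation, and Pd-mediated isomerisation to the prenyl ether).** Fallback: build the tertiary ether through the alkyne. Cu-catalysed O-alkylation with 2-methylbut-3-yn-2-yl trifluoroacetate (CuCl2 cat., DBU, MeCN, 0 °C) gives the 1,1-dimethylpropargyl ether, and Lindlar semihydrogenation then gives 5.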